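Slowness is the first suspect when a flask must stop at a set part after a set time, but this flask can be reckoned by a count.

electrophile 0.050 M; time 4.0 d

    electrophile + nucleophile → acid set free + target (k1 = 11 M⁻¹ h⁻¹)
    nucleophile + acid set free ⇌ protonated nucleophile, settled at all times (K2 = 59000 M⁻¹)
    electrophile + target → side product (k3 = 1.5 M⁻¹ h⁻¹)
    electrophile ⇌ dormant form (K4 = 0.81, k4 = 0.15 h⁻¹)
    2 electrophile → self-condensation product (k5 = 0.0016 M⁻¹ h⁻¹)

- the concentration of nucleophile at which the part of the electrophile that has reacted at 4.0 d is just 50%, in M

- percent here means electrophile units held: one side product or self-condensation product counts as two
- for a step with 2 of a species take k times the square, and two of it per event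
- the amount of nucleophile is what is sought; it is there from the start
- run time (flask): 4.0 d

The dormant form counts as reacted here, since the part asked for is what has left the free electrophile. Electrophile and dormant form relax, both ways together by that step alone, with a half-life of 0.0862 d, far shorter than the run, so they stand at balance at 4.0 d. With 50.0% of the charge free, 40.5% sits dormant. The remainder is the product share, the fraction of the charge that has to end in products: 9.50%. Self-condensation takes about 0.384%, far less than that, so the nucleophile has to carry the rest of the product share.

From below: one nucleophile makes one target, and that target can take a second electrophile, so the nucleophile charge is at least about 4.56% of the electrophile charge. From above: the constant of the second step times that lowest charge stands far above one, so each turn ties a second nucleophile up as protonated nucleophile and about half of the nucleophile turns at first. Target has a half-life by the third step of 0.770 d with half the electrophile free, far shorter than the run, so nearly all of that early target becomes side product. The charge is then at most about 9.50%, which is 0.00475 M.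

The forecast, holding that “Each turn of step 1 also ties up a second nucleophile as its salt”, names 0.023 M, above this bracket.

The flask gives 0.00328 M, or 6.57% of the electrophile charge, inside the bracket. In that flask at 4.00 d, 0.350% of the charged nucleophile is still free. The product share over that charge reads 1.45 electrophile units per nucleophile charged. With 80.0% of that nucleophile at the same units per nucleophile, the product share becomes 7.60%, which puts the reacted part at 49.0%; that flask gives 49.1%.

(The numbers were chosen freely; what happens was integrated by code.)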